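**Plan**

- Retrosynthesis: after removal of the silyl ethers and the tert-butyl ester, both depside C(=O)–O4 units are taken back one oxidation level to ArCH2–O4 ethers. The two benzylic CH2–O4 bonds are then cut, which leaves three gallate-derived rings (C, B, A).
- Enabling feature: each depside carbonyl carbon lies between C1 of one benzene ring and the O4 oxygen of the next ring. As a CH2 group this link is a benzyl aryl ether that can be installed at O4 (para to the carboxyl, the most acidic hydroxyl) and cannot shift to O3.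
- Forward: no ring is formed. The chain is joined C→B→A by two O4-alkylations with benzylic bromides (ring C bromide on methyl gallate, then ring B bromide on tert-butyl gallate), each followed by silylation.
- Both methylene groups are then oxidised to carbonyls in one mediated anodic oxygenation. Acidolysis of the tert-butyl ester and acidic fluoride desilylation complete the synthesis.
- Stereochemistry: the target has no stereocentre, so none is set or at risk.

Key step: step 11

Remark: the target is taken as the para,para-depside drawn. A galloyl group on O4 can shift to a free neighbouring hydroxyl in neutral or basic media, so every operation after the phenols are freed is kept acidic; anhydrous gallic acid is assumed.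

**Route**

Step 1
Reactants: 1 methyl gallate; 2 tert-butyldimethylsilyl chloride
Product: 3 methyl 3,4,5-tris(tert-butyldimethylsilyloxy)benzoate
Conditions: 2 (3.6 equiv, of which three are taken up), imidazole (7 equiv), DMF, rt
Reagents that add atoms: tert-butyldimethylsilyl chloride (second and third equivalents of 2), CC(C)(C)[Si](C)(C)Cl.CC(C)(C)[Si](C)(C)Cl
Why: Imidazole-promoted O-silylation of all three phenols, one equivalent of silyl chloride per hydroxyl, is standard for gallates and leaves the methyl ester untouched.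

Step 2
Reactants: 3 methyl 3,4,5-tris(tert-butyldimethylsilyloxy)benzoate
Product: 4 [3,4,5-tris(tert-butyldimethylsilyloxy)phenyl]methanol
Conditions: i-Bu2AlH (2.5 equiv), CH2Cl2, −78 to 0 °C; aq. potassium sodium tartrate
Reagents that add atoms: none
Why: Aluminium hydride reduction of the ester to the primary alcohol, which aryl silyl ethers tolerate at low temperature.

Step 3
Reactants: 4 [3,4,5-tris(tert-butyldimethylsilyloxy)phenyl]methanol
Product: 5 5-(bromomethyl)-1,2,3-tris(tert-butyldimethylsilyloxy)benzene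
Conditions: CBr4 (1.3 equiv), PPh3 (1.3 equiv), CH2Cl2, 0 °C; rapid filtration through silica, used at once
Reagents that add atoms: tetrabromomethane, BrC(Br)(Br)Br
Why: Appel reaction of a benzylic alcohol under neutral conditions, which keeps the silyl ethers intact.

Step 4
Reactants: 5 5-(bromomethyl)-1,2,3-tris(tert-butyldimethylsilyloxy)benzene; 1 methyl gallate
Product: 6 methyl 3,5-dihydroxy-4-[[3,4,5-tris(tert-butyldimethylsilyloxy)phenyl]methoxy]benzoate
Conditions: 1 (1.5 equiv), KHCO3 (1.5 equiv), DMF, rt, argon, dark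
Reagents that add atoms: none
Why: Williamson ether synthesis in which KHCO3 ionises only the 4-hydroxyl (para to the ester carbonyl, the most acidic of the three), so the bromide is attacked by O4 alone, the selectivity known for benzyl halide/KHCO3 alkylation of methyl gallate.

Step 5
Reactants: 6 methyl 3,5-dihydroxy-4-[[3,4,5-tris(tert-butyldimethylsilyloxy)phenyl]methoxy]benzoate; 2 tert-butyldimethylsilyl chloride
Product: 7 methyl 3,5-bis(tert-butyldimethylsilyloxy)-4-[[3,4,5-tris(tert-butyldimethylsilyloxy)phenyl]methoxy]benzoate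
Conditions: 2 (3 equiv, of which two are taken up), imidazole (6 equiv), DMF, 40 °C
Reagents that add atoms: tert-butyldimethylsilyl chloride (second equivalent of 2), CC(C)(C)[Si](C)(C)Cl
Why: Imidazole-promoted silylation of the two remaining phenols, one equivalent of silyl chloride each; the O4 ether is fixed and cannot exchange places with a silyl group.

Step 6
Reactants: 7 methyl 3,5-bis(tert-butyldimethylsilyloxy)-4-[[3,4,5-tris(tert-butyldimethylsilyloxy)phenyl]methoxy]benzoate
Product: 8 [3,5-bis(tert-butyldimethylsilyloxy)-4-[[3,4,5-tris(tert-butyldimethylsilyloxy)phenyl]methoxy]phenyl]methanol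
Conditions: i-Bu2AlH (2.5 equiv), CH2Cl2, −78 to 0 °C; aq. potassium sodium tartrate
Reagents that add atoms: none
Why: Aluminium hydride reduction of the ester to the benzylic alcohol, with the benzyl aryl ether and silyl ethers inert.

Step 7
Reactants: 8 [3,5-bis(tert-butyldimethylsilyloxy)-4-[[3,4,5-tris(tert-butyldimethylsilyloxy)phenyl]methoxy]phenyl]methanol
Product: 9 5-(bromomethyl)-1,3-bis(tert-butyldimethylsilyloxy)-2-[[3,4,5-tris(tert-butyldimethylsilyloxy)phenyl]methoxy]benzene
Conditions: CBr4 (1.3 equiv), PPh3 (1.3 equiv), CH2Cl2, 0 °C; rapid filtration through silica, used at once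
Reagents that add atoms: tetrabromomethane, BrC(Br)(Br)Br
Why: Appel reaction of the benzylic alcohol under neutral conditions that spare silyl ethers and the existing ether link.

Step 8
Reactants: 10 gallic acid
Product: 11 tert-butyl 3,4,5-trihydroxybenzoate
Conditions: tert-butyl 2,2,2-trichloroacetimidate (2.5 equiv), THF, rt to 50 °C, argon
Reagents that add atoms: tert-butyl 2,2,2-trichloroacetimidate, CC(C)(C)OC(=N)C(Cl)(Cl)Cl
Why: Uncatalysed trichloroacetimidate esterification, in which only the carboxylic acid is acidic enough to protonate the imidate and capture the tert-butyl cation, so the phenols stay free.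

Step 9
Reactants: 9 5-(bromomethyl)-1,3-bis(tert-butyldimethylsilyloxy)-2-[[3,4,5-tris(tert-butyldimethylsilyloxy)phenyl]methoxy]benzene; 11 tert-butyl 3,4,5-trihydroxybenzoate
Product: 12 tert-butyl 3,5-dihydroxy-4-[[3,5-bis(tert-butyldimethylsilyloxy)-4-[[3,4,5-tris(tert-butyldimethylsilyloxy)phenyl]methoxy]phenyl]methoxy]benzoate
Conditions: 11 (1.5 equiv), KHCO3 (1.5 equiv), DMF, rt, argon
Reagents that add atoms: none
Why: Second Williamson ether synthesis with the same acidity-based O4 selectivity; the tert-butyl ester is stable to bicarbonate.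

Step 10
Reactants: 12 tert-butyl 3,5-dihydroxy-4-[[3,5-bis(tert-butyldimethylsilyloxy)-4-[[3,4,5-tris(tert-butyldimethylsilyloxy)phenyl]methoxy]phenyl]methoxy]benzoate; 2 tert-butyldimethylsilyl chloride
Product: 13 tert-butyl 3,5-bis(tert-butyldimethylsilyloxy)-4-[[3,5-bis(tert-butyldimethylsilyloxy)-4-[[3,4,5-tris(tert-butyldimethylsilyloxy)phenyl]methoxy]phenyl]methoxy]benzoate
Conditions: 2 (3 equiv, of which two are taken up), imidazole (6 equiv), DMF, 40 °C
Reagents that add atoms: tert-butyldimethylsilyl chloride (second equivalent of 2), CC(C)(C)[Si](C)(C)Cl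
Why: Imidazole-promoted silylation of the last two phenols, one equivalent of silyl chloride each, gives a substrate whose only activated C–H bonds are the two ArCH2–O groups.

Step 11
Reactants: 13 tert-butyl 3,5-bis(tert-butyldimethylsilyloxy)-4-[[3,5-bis(tert-butyldimethylsilyloxy)-4-[[3,4,5-tris(tert-butyldimethylsilyloxy)phenyl]methoxy]phenyl]methoxy]benzoate
Product: 14 tert-butyl 3,5-bis(tert-butyldimethylsilyloxy)-4-[3,5-bis(tert-butyldimethylsilyloxy)-4-[3,4,5-tris(tert-butyldimethylsilyloxy)benzoyl]oxybenzoyl]oxybenzoate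
Conditions: N-hydroxyphthalimide (0.4 equiv), 2,6-lutidine (2 equiv), LiClO4 (0.1 M), O2 (1 atm), MeCN/CH2Cl2 (3:1), divided cell, reticulated vitreous carbon anode, Pt cathode, anode held at the potential of the mediator wave (set by cyclic voltammetry), rt
Reagents that add atoms: dioxygen, O=O
Why: Proposed new method: at the anode the N-hydroxyphthalimide/2,6-lutidine pair is oxidised by proton-coupled electron transfer to the phthalimide N-oxyl radical, which abstracts a hydrogen atom from each ArCH2–OAr' carbon; the carbon radical captures O2, chain transfer from N-hydroxyphthalimide gives an α-aryloxy hydroperoxide, and base-assisted loss of water (Kornblum–DeLaMare type) delivers the aryl ester, so two C=O bonds are made while no ring closes and no stereocentre is created. The closest known reaction types are the N-hydroxyphthalimide-mediated anodic oxygenation of benzylic methylene groups to ketones and the chemical oxidation of benzyl ethers to benzoates; applying this to two benzyl aryl ether links in one molecule is the untested part. The step needs hydrogen abstraction to outrun direct electron transfer from the oxygenated arenes, which the low potential of the mediator couple and the silyl ethers (weaker donors than alkyl ethers) should secure; silyl ethers and the tert-butyl ester also offer no C–H bond activated by an arene or an oxygen. The two silyloxy groups flanking each O4 twist the ArO–CH2 bond out of the ring plane, which leaves an oxygen lone pair free to stabilise the radical and later shields the new ester carbonyl from the N-hydroxyphthalimide anion. Dehydration of the hydroperoxide, and not its collapse to aldehyde and phenol, is favoured by the non-nucleophilic base, the dry medium and a fluoride-free electrolyte that also protects the silyl ethers.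

Step 12
Reactants: 14 tert-butyl 3,5-bis(tert-butyldimethylsilyloxy)-4-[3,5-bis(tert-butyldimethylsilyloxy)-4-[3,4,5-tris(tert-butyldimethylsilyloxy)benzoyl]oxybenzoyl]oxybenzoate
Product: 15 3,5-bis(tert-butyldimethylsilyloxy)-4-[3,5-bis(tert-butyldimethylsilyloxy)-4-[3,4,5-tris(tert-butyldimethylsilyloxy)benzoyl]oxybenzoyl]oxybenzoic acid
Conditions: CF3CO2H/CH2Cl2 (1:1), 0 °C to rt; co-evaporation with toluene
Reagents that add atoms: none
Why: Acidolysis of the tert-butyl ester (E1 loss of 2-methylpropene) in anhydrous CF3CO2H, which hindered aryl silyl ethers and aryl benzoates survive; with every phenol still silylated the tert-butyl cation finds no nucleophilic ring.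

Step 13
Reactants: 15 3,5-bis(tert-butyldimethylsilyloxy)-4-[3,5-bis(tert-butyldimethylsilyloxy)-4-[3,4,5-tris(tert-butyldimethylsilyloxy)benzoyl]oxybenzoyl]oxybenzoic acid
Product: 16 3,5-dihydroxy-4-[3,5-dihydroxy-4-(3,4,5-trihydroxybenzoyl)oxybenzoyl]oxybenzoic acid
Conditions: HF·pyridine (excess), THF, polypropylene vessel, 0 °C to rt; EtOAc/0.5 M HCl; reverse-phase chromatography (MeCN/H2O, 0.1% HCO2H), lyophilisation
Reagents that add atoms: none
Why: Fluoride-driven Si–O cleavage by the acidic HF·pyridine complex removes all seven aryl silyl ethers while the phenols stay protonated, which suppresses galloyl migration from O4 to O3 and ester solvolysis.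

**Compound list**

1 | methyl gallate (methyl 3,4,5-trihydroxybenzoate) | COC(=O)c1cc(O)c(O)c(O)c1 | starting material
2 | tert-butyldimethylsilyl chloride | CC(C)(C)[Si](C)(C)Cl | starting material
3 | methyl 3,4,5-tris(tert-butyldimethylsilyloxy)benzoate | COC(=O)c1cc(O[Si](C)(C)C(C)(C)C)c(O[Si](C)(C)C(C)(C)C)c(O[Si](C)(C)C(C)(C)C)c1 | intermediate
4 | [3,4,5-tris(tert-butyldimethylsilyloxy)phenyl]methanol | OCc1cc(O[Si](C)(C)C(C)(C)C)c(O[Si](C)(C)C(C)(C)C)c(O[Si](C)(C)C(C)(C)C)c1 | intermediate
5 | 5-(bromomethyl)-1,2,3-tris(tert-butyldimethylsilyloxy)benzene | BrCc1cc(O[Si](C)(C)C(C)(C)C)c(O[Si](C)(C)C(C)(C)C)c(O[Si](C)(C)C(C)(C)C)c1 | intermediate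
6 | methyl 3,5-dihydroxy-4-[[3,4,5-tris(tert-butyldimethylsilyloxy)phenyl]methoxy]benzoate | COC(=O)c1cc(O)c(OCc2cc(O[Si](C)(C)C(C)(C)C)c(O[Si](C)(C)C(C)(C)C)c(O[Si](C)(C)C(C)(C)C)c2)c(O)c1 | intermediate
7 | methyl 3,5-bis(tert-butyldimethylsilyloxy)-4-[[3,4,5-tris(tert-butyldimethylsilyloxy)phenyl]methoxy]benzoate | COC(=O)c1cc(O[Si](C)(C)C(C)(C)C)c(OCc2cc(O[Si](C)(C)C(C)(C)C)c(O[Si](C)(C)C(C)(C)C)c(O[Si](C)(C)C(C)(C)C)c2)c(O[Si](C)(C)C(C)(C)C)c1 | intermediate
8 | [3,5-bis(tert-butyldimethylsilyloxy)-4-[[3,4,5-tris(tert-butyldimethylsilyloxy)phenyl]methoxy]phenyl]methanol | OCc1cc(O[Si](C)(C)C(C)(C)C)c(OCc2cc(O[Si](C)(C)C(C)(C)C)c(O[Si](C)(C)C(C)(C)C)c(O[Si](C)(C)C(C)(C)C)c2)c(O[Si](C)(C)C(C)(C)C)c1 | intermediate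
9 | 5-(bromomethyl)-1,3-bis(tert-butyldimethylsilyloxy)-2-[[3,4,5-tris(tert-butyldimethylsilyloxy)phenyl]methoxy]benzene | BrCc1cc(O[Si](C)(C)C(C)(C)C)c(OCc2cc(O[Si](C)(C)C(C)(C)C)c(O[Si](C)(C)C(C)(C)C)c(O[Si](C)(C)C(C)(C)C)c2)c(O[Si](C)(C)C(C)(C)C)c1 | intermediate
10 | gallic acid (3,4,5-trihydroxybenzoic acid) | O=C(O)c1cc(O)c(O)c(O)c1 | starting material
11 | tert-butyl 3,4,5-trihydroxybenzoate | CC(C)(C)OC(=O)c1cc(O)c(O)c(O)c1 | intermediate
12 | tert-butyl 3,5-dihydroxy-4-[[3,5-bis(tert-butyldimethylsilyloxy)-4-[[3,4,5-tris(tert-butyldimethylsilyloxy)phenyl]methoxy]phenyl]methoxy]benzoate | CC(C)(C)OC(=O)c1cc(O)c(OCc2cc(O[Si](C)(C)C(C)(C)C)c(OCc3cc(O[Si](C)(C)C(C)(C)C)c(O[Si](C)(C)C(C)(C)C)c(O[Si](C)(C)C(C)(C)C)c3)c(O[Si](C)(C)C(C)(C)C)c2)c(O)c1 | intermediate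
13 | tert-butyl 3,5-bis(tert-butyldimethylsilyloxy)-4-[[3,5-bis(tert-butyldimethylsilyloxy)-4-[[3,4,5-tris(tert-butyldimethylsilyloxy)phenyl]methoxy]phenyl]methoxy]benzoate | CC(C)(C)OC(=O)c1cc(O[Si](C)(C)C(C)(C)C)c(OCc2cc(O[Si](C)(C)C(C)(C)C)c(OCc3cc(O[Si](C)(C)C(C)(C)C)c(O[Si](C)(C)C(C)(C)C)c(O[Si](C)(C)C(C)(C)C)c3)c(O[Si](C)(C)C(C)(C)C)c2)c(O[Si](C)(C)C(C)(C)C)c1 | intermediate
14 | tert-butyl 3,5-bis(tert-butyldimethylsilyloxy)-4-[3,5-bis(tert-butyldimethylsilyloxy)-4-[3,4,5-tris(tert-butyldimethylsilyloxy)benzoyl]oxybenzoyl]oxybenzoate | CC(C)(C)OC(=O)c1cc(O[Si](C)(C)C(C)(C)C)c(OC(=O)c2cc(O[Si](C)(C)C(C)(C)C)c(OC(=O)c3cc(O[Si](C)(C)C(C)(C)C)c(O[Si](C)(C)C(C)(C)C)c(O[Si](C)(C)C(C)(C)C)c3)c(O[Si](C)(C)C(C)(C)C)c2)c(O[Si](C)(C)C(C)(C)C)c1 | intermediate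
15 | 3,5-bis(tert-butyldimethylsilyloxy)-4-[3,5-bis(tert-butyldimethylsilyloxy)-4-[3,4,5-tris(tert-butyldimethylsilyloxy)benzoyl]oxybenzoyl]oxybenzoic acid | OC(=O)c1cc(O[Si](C)(C)C(C)(C)C)c(OC(=O)c2cc(O[Si](C)(C)C(C)(C)C)c(OC(=O)c3cc(O[Si](C)(C)C(C)(C)C)c(O[Si](C)(C)C(C)(C)C)c(O[Si](C)(C)C(C)(C)C)c3)c(O[Si](C)(C)C(C)(C)C)c2)c(O[Si](C)(C)C(C)(C)C)c1 | intermediate
16 | 3,5-dihydroxy-4-[3,5-dihydroxy-4-(3,4,5-trihydroxybenzoyl)oxybenzoyl]oxybenzoic acid (CNP0121783.0) | O=C(O)c1cc(O)c(OC(=O)c2cc(O)c(OC(=O)c3cc(O)c(O)c(O)c3)c(O)c2)c(O)c1 | target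

**Totals and risks**

Total step count: 13. Longest linear sequence: 12 steps (steps 1–7 and 9–13, from methyl gallate); step 8 is a one-step side branch.

Steps most likely to fail:

1. Step 11 (proposed new method). Direct electron transfer from the oxygenated arenes may compete with hydrogen abstraction, the peroxy intermediate may fragment to aldehyde and phenol and so break the chain, or the reaction may stall after the first oxidation. The fallback builds the two ester bonds by conventional acylation in a benzyl ether series; it sets out from 11 and comes back to the route at 16. O4-selective allylation of 11 (allyl bromide, KHCO3, DMF) should give tert-butyl 3,5-dihydroxy-4-(prop-2-enyloxy)benzoate F1, and benzylation (BnBr, K2CO3, DMF) then gives tert-butyl 3,5-bis(benzyloxy)-4-(prop-2-enyloxy)benzoate F2. Deallylation (Pd(PPh3)4 cat., morpholine, THF) frees tert-butyl 3,5-bis(benzyloxy)-4-hydroxybenzoate F3. Steglich esterification of this phenol with purchased 3,4,5-tris(benzyloxy)benzoic acid (N-(3-dimethylaminopropyl)-N'-ethylcarbodiimide hydrochloride, DMAP, CH2Cl2) gives tert-butyl 3,5-bis(benzyloxy)-4-[3,4,5-tris(benzyloxy)benzoyl]oxybenzoate F4, which CF3CO2H/CH2Cl2 converts into 3,5-bis(benzyloxy)-4-[3,4,5-tris(benzyloxy)benzoyl]oxybenzoic acid F5. A second Steglich esterification of this acid with another portion of the phenol gives tert-butyl 3,5-bis(benzyloxy)-4-[3,5-bis(benzyloxy)-4-[3,4,5-tris(benzyloxy)benzoyl]oxybenzoyl]oxybenzoate F6, and CF3CO2H/CH2Cl2 gives 3,5-bis(benzyloxy)-4-[3,5-bis(benzyloxy)-4-[3,4,5-tris(benzyloxy)benzoyl]oxybenzoyl]oxybenzoic acid F7. Neutral hydrogenolysis (H2, 10% Pd/C, THF/EtOAc) then delivers 16.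

2. Step 4. Phenoxide or bromide may strip the para silyl group of bromide 5, which triggers 1,6-elimination and oligomerisation; silyl transfer to the gallate and over-alkylation at O3/O5 are further risks. The fallback avoids the bromide and the base: a Mitsunobu etherification of alcohol 4 with methyl gallate 1 (PPh3, diisopropyl azodicarboxylate, THF, 0 °C) should again engage the most acidic hydroxyl, O4. It sets out from 4 and 1 and comes back at 6.

3. Step 13. A galloyl group may migrate from O4 to a freed neighbouring hydroxyl, or an aryl ester may be cleaved, during desilylation and the aqueous handling of the free polyphenolic acid. The fallback reverses the order of the two deprotections so that the last reagent is a volatile acid; it sets out from 14 and comes back at 16. Compound 14 is desilylated first (HF·pyridine, THF, 0 °C) to tert-butyl 3,5-dihydroxy-4-[3,5-dihydroxy-4-(3,4,5-trihydroxybenzoyl)oxybenzoyl]oxybenzoate F8, a neutral ester that can be purified and freed of any isomer on silica with an acidified eluent. CF3CO2H/CH2Cl2 containing a little water as cation trap then releases 16, which is isolated by evaporation and lyophilisation alone.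

**Further compounds**

F1 | step 11 | tert-butyl 3,5-dihydroxy-4-(prop-2-enyloxy)benzoate | CC(C)(C)OC(=O)c1cc(O)c(OCC=C)c(O)c1
F2 | step 11 | tert-butyl 3,5-bis(benzyloxy)-4-(prop-2-enyloxy)benzoate | CC(C)(C)OC(=O)c1cc(OCc2ccccc2)c(OCC=C)c(OCc2ccccc2)c1
F3 | step 11 | tert-butyl 3,5-bis(benzyloxy)-4-hydroxybenzoate | CC(C)(C)OC(=O)c1cc(OCc2ccccc2)c(O)c(OCc2ccccc2)c1
F4 | step 11 | tert-butyl 3,5-bis(benzyloxy)-4-[3,4,5-tris(benzyloxy)benzoyl]oxybenzoate | CC(C)(C)OC(=O)c1cc(OCc2ccccc2)c(OC(=O)c2cc(OCc3ccccc3)c(OCc3ccccc3)c(OCc3ccccc3)c2)c(OCc2ccccc2)c1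
F5 | step 11 | 3,5-bis(benzyloxy)-4-[3,4,5-tris(benzyloxy)benzoyl]oxybenzoic acid | OC(=O)c1cc(OCc2ccccc2)c(OC(=O)c2cc(OCc3ccccc3)c(OCc3ccccc3)c(OCc3ccccc3)c2)c(OCc2ccccc2)c1
F6 | step 11 | tert-butyl 3,5-bis(benzyloxy)-4-[3,5-bis(benzyloxy)-4-[3,4,5-tris(benzyloxy)benzoyl]oxybenzoyl]oxybenzoate | CC(C)(C)OC(=O)c1cc(OCc2ccccc2)c(OC(=O)c2cc(OCc3ccccc3)c(OC(=O)c3cc(OCc4ccccc4)c(OCc4ccccc4)c(OCc4ccccc4)c3)c(OCc3ccccc3)c2)c(OCc2ccccc2)c1
F7 | step 11 | 3,5-bis(benzyloxy)-4-[3,5-bis(benzyloxy)-4-[3,4,5-tris(benzyloxy)benzoyl]oxybenzoyl]oxybenzoic acid | OC(=O)c1cc(OCc2ccccc2)c(OC(=O)c2cc(OCc3ccccc3)c(OC(=O)c3cc(OCc4ccccc4)c(OCc4ccccc4)c(OCc4ccccc4)c3)c(OCc3ccccc3)c2)c(OCc2ccccc2)c1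
F0 | step 4 | none | none
F8 | step 13 | tert-butyl 3,5-dihydroxy-4-[3,5-dihydroxy-4-(3,4,5-trihydroxybenzoyl)oxybenzoyl]oxybenzoate | CC(C)(C)OC(=O)c1cc(O)c(OC(=O)c2cc(O)c(OC(=O)c3cc(O)c(O)c(O)c3)c(O)c2)c(O)c1
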